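Watch the target. You asked for a quick number on the 0.20 M flask, with the hunch that side product simply follows the starting material; that is part of it, and target is the rest.

| flask | starting material | second substrate | reagent | free catalyst | remark | time |
|---|---|---|---|---|---|---|
| north | 0.10 M | 0.20 M | 0.22 M | 10 mM | run made earlier |  |
| east | 0.40 M | 0.20 M | 0.22 M | 10 mM | run made earlier |  |
| flask | 0.20 M | 0.200 M | 0.220 M | 10 mM |  | 30 h |

| run | time / h | target / % | side product / % |
|---|---|---|---|
| north | 8.00 | 17 | 5 |
| north | 15.0 | 26 | 11 |
| north | 25.0 | 24 | 19 |
| north | 30.0 | 34 | 24 |
| east | 8.00 | 8 | 12 |
| east | 15.0 | 8 | 19 |
| east | 25.0 | 6 | 35 |
| east | 30.0 | 6 | 41 |

(each reading ± 2 percentage points)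

- percentages count the starting material that a species holds: one side product counts as two
- the numbers in the tables scatter by 2 percentage points (one standard deviation)

- target present at 30 h, in percent of the starting material charged
- side product present at 30 h, in percent of the starting material charged
- starting material present at 30 h, in percent of the starting material charged
- concentration of catalyst intermediate B at 30 h, in M

Averaged over its readings, target stands at 0.0253 M in the north run and 0.0280 M in the east run, nearly equal although their charges of starting material were 0.10 M and 0.40 M. North's target still drifts upward, but east's has stalled, while side product grows in both. So I test a rate proportional to starting material times target, counting starting material as the charge less target and side product. Between the first and last readings, east gives 0.354 /M/h and north 0.285 /M/h. I carry their mean, 0.319 /M/h, as the coupling constant: side product formed per hour, divided by starting material times target.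

In this test rate, side product is pseudo-first-order in starting material for as long as target stands level, so target is the concentration to follow. For your flask I take target at 0.0266 M, which is 13.3% of the charge. I take starting material at a mean 63.2%, midway between the two runs. Each side product counts twice, so starting from the runs' mean at 8.00 h, I reach 32.2% side product, leaving 54.5% starting material. Catalyst intermediate B is not among the readings, so I can say of it that it lies below the 10 mM of catalyst charged.

The forecast, by another route (“which slowly releases side product”), gave 20% target, above mine, with 30% side product, 47% starting material and 0.004 M of catalyst intermediate B.

The flask gives 16.1% target, 34.1% side product, 49.0% starting material and 0.00240 M of catalyst intermediate B.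

    starting material + free catalyst ⇌ catalyst intermediate A (K = 3.00 /M, k = 13.0 /M/h)
    reagent + catalyst intermediate A → free catalyst + target (k = 13.0 /M/h)
    second substrate + free catalyst ⇌ catalyst intermediate B (K = 5.50 /M, k = 32.0 /M/h)
    reagent + catalyst intermediate B → free catalyst + second product (k = 14.0 /M/h)
    starting material + target → side product (k = 0.320 /M/h)

In the flask, target reached 16.1% by 15.0 h and stood at 16.1% at 30.0 h, while reagent fell from 37.4% to 15.8% of its charge and starting material with target raised side product from 15.9% to 34.1%. Over that stretch, the coupling constant with the flask's own target and mean starting material gives 18 percentage points, and the flask's side product gained 18 points. In a neighbour flask charged with 0.50 M of second substrate, target ended at 6.76%, and supposing that level for the whole time gives 22.1% side product, where that neighbour flask holds 22.1%.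

(The data stem from a simulated flask with made-up constants; noise was put on by code.)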